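Readings and results were generated by integration on assumed constants, noise included.

Slowness comes first: how long does the starting material last? In the eta run it falls from 78.9% at 0.250 h to 5.7% at 3.00 h, which reads as a first-order constant of 0.956 h⁻¹.

| setting | eta | alpha | theta | violet | blue | green | red |
|---|---|---|---|---|---|---|---|
| starting material | 0.30 M | 0.30 M | 0.30 M | 0.30 M | 0.30 M | 0.30 M | 0.30 M |
| first nucleophile | 0.70 equiv | 0.47 equiv | 1 equiv | 0.700 equiv | 0.700 equiv (in portions, 3, over 4.0 h) | 0.700 equiv (fed, over 4.0 h) | 0.700 equiv |
| second nucleophile | 1 equiv | 1 equiv | 1 equiv | 1.00 equiv | 1.00 equiv | 1.00 equiv | 1.00 equiv (fed, over 4.0 h) |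
| remark | run made earlier | run made earlier | run made earlier | everything together at the start | first portion at the start, last at 4.0 h | all else is in the flask from the start; the feed brings no volume worth counting | all else is in the flask from the start; the feed brings no volume worth counting |
| time |  |  |  | 5.0 h | 5.0 h | 5.0 h | 5.0 h |

| run | time / h | target / % | starting material / % |
|---|---|---|---|
| eta | 0.250 | 5.3 | 78.9 |
| eta | 0.417 | 7.1 | 66.9 |
| eta | 0.833 | 11.2 | 45.4 |
| eta | 1.50 | 15.6 | 23.5 |
| eta | 3.00 | 19.6 | 5.7 |
| alpha | 0.250 | 3.1 | 78.3 |
| alpha | 0.417 | 4.9 | 67.0 |
| alpha | 0.833 | 8.2 | 44.7 |
| alpha | 1.50 | 11.0 | 23.3 |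
| alpha | 3.00 | 14.5 | 5.5 |
| theta | 0.250 | 6.3 | 78.9 |
| theta | 0.417 | 9.4 | 67.8 |
| theta | 0.833 | 14.2 | 44.9 |
| theta | 1.50 | 20.2 | 23.5 |
| theta | 3.00 | 25.0 | 5.8 |

(readings scatter by 0.3 percentage points)

- which flask leads in amount of target, in percent of the starting material charged ("all alike" within 1.5 percentage points) (violet / blue / green / red / all alike)
- how much target is there at the end, in percent of the starting material charged: violet
- how much target is there at the end, in percent of the starting material charged: blue
- how much target is there at the end, in percent of the starting material charged: green
- how much target is there at the end, in percent of the starting material charged: red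

- percentages count the starting material that a species holds: one side product B counts as two
- what was read earlier has a scatter of 0.3 percentage points, one standard deviation
- candidate steps: starting material -> intermediate; first nucleophile + intermediate -> target; second nucleophile + intermediate -> other capture product; intermediate -> solvolysis product; intermediate -> side product A; first nucleophile <-> dormant form; starting material + intermediate -> side product B

Does the first nucleophile hurry it? No: at 3.00 h the alpha, eta and theta runs read 5.5%, 5.7% and 5.8%, so I take the step from starting material to intermediate as the rate-limiting step.

What does a feed meet, then? A feed of 4.0 h lasts longer than the starting material's mean life, read as 1.05 h, so the starting material goes while the feed is still coming. Averaged over the starting material as it is consumed, the fraction of a steady feed already added is 0.256: the dosing share. For blue's portions, weighed the same way, it is 0.390.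

What is a share worth in target? Work in powers of ten. From alpha to theta, at matching conversion, the charge climbs 0.328 decades and target 0.237, an exponent of 0.721.

And the base? Eta scaled to full conversion gives 20.8%, my figure for violet. Applying the exponent to the shares, I get 7.79% for green and 10.5% for blue.

Now the weak spot: red? The alpha, eta and theta runs stand at 1 equiv, 1 equiv and 1 equiv of second nucleophile, so they offer no change of charge to read its exponent from. I commit to the sign: if it competes for the intermediate, red ends above violet.

The forecast names red as leader, with violet 20.8%, blue 9.5%, green 6% and red 25%, and says of the slow second nucleophile: “Feeding it slowly should lift the target somewhat”. Its blue and green differ from mine.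

At 5.0 h red leads with 32.2%, against violet 20.3%, blue 9.55% and green 7.47%.

    starting material → intermediate (k = 0.0160 min⁻¹)
    first nucleophile + intermediate → target (k = 160 M⁻¹ min⁻¹)
    second nucleophile + intermediate → other capture product (k = 69.0 M⁻¹ min⁻¹)
    intermediate → solvolysis product (k = 5.90 min⁻¹)
    intermediate → side product A (k = 0.260 min⁻¹)
    first nucleophile ⇌ dormant form (K = 4.70, k = 0.500 min⁻¹)
    starting material + intermediate → side product B (k = 0.0170 M⁻¹ min⁻¹)

Red's other capture product ends at 23.1%, violet's at 55.1%. Taking c(second nucleophile) in red, averaged over the starting material as it is consumed, as the dosing share 0.256 of violet's, red's gain in target over violet reads as an exponent of −0.339. Carried to the green neighbour charged with 0.400 equiv of second nucleophile, that exponent reckons green's 7.47% up to 10.2%; the neighbour gives 12.0%.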